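## Structural features

The target joins two heterocycles through one methylene carbon: a (2S)-flavanone (rings A and C, with an unsubstituted phenyl ring B on C2) and a fully substituted 4-hydroxy-2-pyranone (O1', C2'–C6'). The pyranone carries the bridge on C3', a methyl group on C5' and an ethyl group on C6'. Ring A is a hexasubstituted phloroglucinol nucleus: oxygens on C5, C7 and C8a alternate with carbon substituents on C4a (the C4 ketone), C6 (the bridging CH2) and C8 (the 3-methylbut-2-enoyl, or senecioyl, group). C2 is the only stereocentre and has no stereogenic neighbour, but it is a benzylic ether carbon β to the C4 ketone, so base or strong Lewis acid can erase it by retro-oxa-Michael opening to the chalcone. Other fragile elements are the senecioyl enone (a free 7-hydroxyl can add to it and close a 2,2-dimethylchromanone), the acidic enol of the pyranone, and the free phenols, which no acylating intermediate tolerates. The real difficulty is the regiochemistry of ring A (C6 against C8, each flanked by two oxygens) and making an unsymmetrical methylene bridge without symmetrical bis-pyranone or bis-flavanone methanes. The key step exploits the fact that C2', C3' and C4' with the bridging CH2 form a benzylmalonyl unit, while C5' and C6' with their methyl and ethyl groups are the enol of symmetrical pentan-3-one. The pyranone can therefore be closed last by a twofold acylation (C4'–C5' and O1'–C2') on a bridge that is already in place.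

## Logic of the disconnections

26 to 25. The two benzylic C–O bonds on O5 and O7 are the last bonds to be cut in the forward sense. Free phenols cannot be present during an acylation, and the ether on O7 also keeps the senecioyl ketone from cyclising. Nothing is gained in skeleton, but all earlier chemistry becomes possible. The forward step must cleave two aryl benzyl ethers without touching the enone, the pyranone or C2.

25 to 20 and 22. The bonds C4'–C5' and O1'–C2' are cut. This removes a whole ring and splits off a symmetrical five-carbon fragment without stereochemistry, and because the bridge stays on 20 no symmetrical dimer can form. The forward step needs acylation at carbon before oxygen, with neither base nor Lewis acid near C2 and the enone.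

20 to 19 to 18. The two C–Cl bonds go back to carboxylic acids and then to tert-butyl esters. The dichloride must be made at the last moment and used crude. Acid-labile esters are chosen because saponification would open ring C, whereas the flavanone tolerates acid. The demand is acidolysis that leaves the aryl benzyl ethers and the malonic acid intact.

18 to 17, then to 15 and 16, then to 14. The enone is traced to its propargylic alcohol isomer, the C8–C(alkyne) bond is cut, and the C8–I bond is cut. Friedel–Crafts acylation of a flavanone is not viable, and this sequence is neutral or weakly basic. It must come after ring C is closed, since a free O1 hydroxyl would add to the alkyne or the enone. C8 is the only open position of ring A in 14, so no regiochemical question arises. The demands are oxygen delivery to the aryl-bearing alkyne carbon and a base too weak to open ring C.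

14 to 12 and 13. The C2–phenyl bond is cut. This reduces the only stereocentre to a planar chromone and an achiral boronic acid, with the configuration supplied by a catalyst. The forward step needs face selectivity and a medium that does not open the product.

12 to 10. O1–C2 and C2–C3 are cut, so C2 becomes a one-carbon reagent. The gain is a plain 2-hydroxyacetophenone. The forward step must not disturb the malonate.

10 to 7 and 8, then to 6. The C4a–C4 (aryl–acyl) bond is cut through an aryl iodide. Lewis-acid acylation would destroy the tert-butyl esters and benzyl ethers, so a neutral cross-coupling is used. The two positions ortho to the hydroxyl in 6 are equivalent, so the only demand is monoiodination.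

6 to 5 to 3 and 4. The CH2–CH bond is cut as a C=C bond. The bridge carbon is thereby the formyl carbon of 3 and is fixed between the two benzyl ethers. The condensation must work on a hindered, electron-rich aldehyde.

3 to 1. The aryl–CHO bond is cut. Formylation para to the free hydroxyl of 1 sets the whole substitution pattern of ring A: bridge between the two ethers, free hydroxyl destined to become O1. The demand is para over ortho selectivity.

22 to 21. The O–Si bond is cut. The ketone is symmetrical, so only one regioisomer exists.

## Other disconnections considered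

Alternative 1: The cut is through C3–C4 and C2–H of ring C. The salicylaldehyde vinyl ether 2,4-dimethoxy-6-[(1-phenylethenyl)oxy]benzaldehyde A1 would be closed by intramolecular hydroacylation under [Rh(cod)Cl]2 and a chiral SEGPHOS-type bisphosphine to (2S)-5,7-dimethoxyflavanone A2. The formyl C–H bond adds oxidatively to monovalent rhodium, the hydride inserts at the phenyl-bearing olefin carbon (setting C2), and reductive elimination forms C3–C4.

- In its favour: the step is catalytic, atom-economic and base-free, and it sets C2 in the ring closure itself.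
- Against it here: A1 requires 1-phenylvinylation of a hindered, chelated phenol; a 1,1-disubstituted enol ether is a demanding olefin and decarbonylation of the acyl rhodium hydride competes; the 7-O-methyl group of A2 is not chelated and would need conditions that C2 and the enone would not survive.
- The decisive weakness is structural: C6 and C8 of A2 are both open, so the bridge and the senecioyl group would have to be placed by electrophilic substitutions with no inherent C6/C8 preference.
- Comparison: in setting the stereocentre without a boronic acid or water, and in steps to a flavanone core, this alternative is the better one. The chosen plan spends seven steps to reach 14, but there the bridge carbon already sits on C6 and the pyranone precursor is attached, so overall step economy and regiochemical safety favour the chosen plan.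

Alternative 2: The cut is the C4a–C5 bond of ring A. Methyl 3-oxo-4-[(2S)-4-oxo-2-phenyl-3,4-dihydro-2H-pyran-6-yl]butanoate A3 would be enolised by Mg(OMe)2; C4a would attack the ester carbon in a Claisen condensation and the triketone would aromatise to (2S)-5,7-dihydroxyflavanone A4.

- In its favour: it mirrors the polyketide folding, needs no protecting group on ring A, is driven by aromatisation, and delivers the free phloroglucinol, the natural nucleophile for a biomimetic methylene bridge.
- Against it here: the stereocentre of A3 is an ether carbon β to a ketone and is exposed to methoxide, so E1cB opening and loss of configuration are a real risk; A3 needs an asymmetric hetero-Diels–Alder reaction and chain extension.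
- A4 has two equally nucleophilic positions, so bridging with formaldehyde and a pyranone would be expected to give C6/C8 mixtures and symmetrical dimers, and senecioylation would be no more selective.
- Comparison: in protecting-group economy and in length to the flavanone core this alternative is the better one, and its ring-forming step is mechanistically as sound as the key step chosen. The chosen plan is the better one in control of the C6/C8 pattern and of the unsymmetrical bridge.

Alternative 3: The cut is through C8a–O1 and C4a–C4 of ring C. CsF would release 3,5-bis(benzyloxy)benzyne from 3,5-bis(benzyloxy)-2-(trimethylsilyl)phenyl trifluoromethanesulfonate A5. The hydroxyl of methyl (3S)-3-hydroxy-3-phenylpropanoate A6 would add at C8a and the aryl anion at C4a would attack the ester carbonyl, giving (2S)-5,7-bis(benzyloxy)flavanone A7.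

- In its favour: ring C forms in one convergent step; C2 comes from an inexpensive enantiopure hydroxy ester and needs no catalyst control; the alkoxy group directs the nucleophile to the distal aryne carbon, so the regiochemistry is sound; A7 carries the same benzyl ethers as the chosen plan.
- Against it here: A5 takes several steps; the fluoride and alkoxide medium threatens A6 (retro-aldol, elimination to the cinnamate) and the β-aryloxy ketone product (retro-oxa-Michael); and A7 again has C6 and C8 unsubstituted on a ring deactivated by the ketone.
- Comparison: in convergence and in the origin of the stereocentre this alternative is the better one. In mechanism-based regiocontrol of ring closure it is the equal of the chosen plan. It is the weaker one for the later differentiation of C6 and C8 and for the bridge, which the chosen plan settles before ring C exists.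

Key step: step 14

Remark: the descriptor of C2 read from the structure is S; flavanone numbering (O1, C2–C8a) and primed pyranone numbering (O1', C2'–C6') are used throughout.

Remark: twofold benzylation of 2,4,6-trihydroxybenzaldehyde would leave a chelated hydroxyl ortho to the formyl group. The route needs the free hydroxyl para to the formyl carbon (it becomes O1, and the formyl carbon becomes the bridge between the two benzyl ethers), so the aldehyde is made from 1, a catalogue compound, by para-formylation.

Remark: the double-bond geometry of 22 is lost in the pyranone and is therefore immaterial.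

## Route

Step 1
Reactants: 1 3,5-bis(benzyloxy)phenol
Product: 3 2,6-bis(benzyloxy)-4-hydroxybenzaldehyde, via aryl iminium salt 2 (not isolated)
Conditions: POCl3, DMF, MeCN, 0 °C → rt; then aq NaOAc
Reagents that add atoms: N,N-dimethylformamide CN(C)C=O (formyl carbon); water O (carbonyl oxygen)
Why: Vilsmeier–Haack formylation: the chloroiminium ion attacks the carbon para to the free hydroxyl, which all three oxygens activate and which is the preferred site in 3,5-dialkoxyphenols; hydrolysis of 2 releases the aldehyde, and the minor chelated ortho isomer should be separable by chromatography.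

Step 2
Reactants: 3 2,6-bis(benzyloxy)-4-hydroxybenzaldehyde; 4 di-tert-butyl propanedioate (di-tert-butyl malonate)
Product: 5 di-tert-butyl 2-[2,6-bis(benzyloxy)-4-hydroxybenzylidene]propanedioate
Conditions: piperidine (0.2 equiv), AcOH (0.4 equiv), toluene, reflux, Dean–Stark
Reagents that add atoms: none
Why: Knoevenagel condensation under piperidinium acetate catalysis with azeotropic removal of water; both ortho oxygens are etherified, so no coumarin can form, and tert-butyl esters resist aminolysis.

Step 3
Reactants: 5 di-tert-butyl 2-[2,6-bis(benzyloxy)-4-hydroxybenzylidene]propanedioate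
Product: 6 di-tert-butyl 2-[2,6-bis(benzyloxy)-4-hydroxybenzyl]propanedioate
Conditions: NaBH4, THF/EtOH, 0 °C
Reagents that add atoms: none
Why: Conjugate hydride reduction of an alkylidene malonate by NaBH4; the esters, the benzyl ethers and the phenol are inert at 0 °C.

Step 4
Reactants: 6 di-tert-butyl 2-[2,6-bis(benzyloxy)-4-hydroxybenzyl]propanedioate
Product: 7 di-tert-butyl 2-[2,6-bis(benzyloxy)-4-hydroxy-3-iodobenzyl]propanedioate
Conditions: NIS (1.0 equiv, slow addition), CH2Cl2, −40 → 0 °C
Reagents that add atoms: N-iodosuccinimide O=C1CCC(=O)N1I
Why: Electrophilic aromatic iodination ortho to the free phenol; the two ortho positions are equivalent, so only mono- against di-iodination has to be controlled, which one equivalent of reagent at low temperature should achieve.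

Step 5
Reactants: 7 di-tert-butyl 2-[2,6-bis(benzyloxy)-4-hydroxy-3-iodobenzyl]propanedioate; 8 tributyl(1-ethoxyethenyl)stannane
Product: 10 di-tert-butyl 2-[3-acetyl-2,6-bis(benzyloxy)-4-hydroxybenzyl]propanedioate, via enol ether 9 (not isolated)
Conditions: PdCl2(PPh3)2 (5 mol %), toluene, 100 °C; then 1 M HCl, THF, rt
Reagents that add atoms: water O (ketone oxygen)
Why: Stille coupling of the aryl iodide with the 1-ethoxyvinyl stannane (an acetyl anion equivalent) under neutral conditions, then mild acid hydrolysis of enol ether 9; this places the ortho acetyl group without the Lewis acids of a Friedel–Crafts or Fries acylation, which the tert-butyl esters and benzyl ethers would not survive.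

Step 6
Reactants: 10 di-tert-butyl 2-[3-acetyl-2,6-bis(benzyloxy)-4-hydroxybenzyl]propanedioate
Product: 12 di-tert-butyl 2-{[5,7-bis(benzyloxy)-4-oxo-4H-chromen-6-yl]methyl}propanedioate, via enaminone 11 (not isolated)
Conditions: Me2NCH(OMe)2, toluene, 95 °C; concentrate; AcOH, 60 °C
Reagents that add atoms: N,N-dimethylformamide dimethyl acetal COC(OC)N(C)C
Why: Enaminone formation at the acetyl methyl group with the amide acetal, then acid-promoted addition of the phenol to the enaminone β-carbon and loss of dimethylamine (the standard chromone synthesis from a 2-hydroxyacetophenone); the monosubstituted malonate has no second acidic hydrogen with which to condense.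

Step 7
Reactants: 12 di-tert-butyl 2-{[5,7-bis(benzyloxy)-4-oxo-4H-chromen-6-yl]methyl}propanedioate; 13 phenylboronic acid
Product: 14 di-tert-butyl 2-{[(2S)-5,7-bis(benzyloxy)-4-oxo-2-phenylchroman-6-yl]methyl}propanedioate
Conditions: 13 (2.5 equiv), [Rh(OH)(cod)]2 (2.5 mol %), (S)-MeO-F12-BIPHEP (5.5 mol %), toluene/H2O, rt
Reagents that add atoms: none
Why: Rhodium-catalysed asymmetric 1,4-addition of an arylboronic acid to a chromone (Hayashi–Miyaura type): transmetalation gives a phenyl complex of monovalent rhodium, the C2=C3 bond inserts, and protonolysis releases the flavanone, while the electron-poor ligand (S)-6,6'-dimethoxy-2,2'-bis[bis(3,4,5-trifluorophenyl)phosphino]biphenyl keeps the medium near neutral so that ring C should not open. C2 is set by the ligand: by the quadrant model under which (S)-biaryl bisphosphines give (S)-3-arylcyclohexanones, phenyl should add to the face that gives 2S, and the antipodal ligand is available should the sense prove opposite.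

Step 8
Reactants: 14 di-tert-butyl 2-{[(2S)-5,7-bis(benzyloxy)-4-oxo-2-phenylchroman-6-yl]methyl}propanedioate
Product: 15 di-tert-butyl 2-{[(2S)-5,7-bis(benzyloxy)-8-iodo-4-oxo-2-phenylchroman-6-yl]methyl}propanedioate
Conditions: NIS (1.1 equiv), TFA (0.2 equiv), MeCN, 0 °C → rt
Reagents that add atoms: N-iodosuccinimide O=C1CCC(=O)N1I
Why: Electrophilic aromatic iodination; C8 is the only unsubstituted position of ring A and is activated by O1 and both benzyloxy groups, whereas ring B and the benzyl rings are unactivated; catalytic acid leaves C2 and the tert-butyl esters alone.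

Step 9
Reactants: 15 di-tert-butyl 2-{[(2S)-5,7-bis(benzyloxy)-8-iodo-4-oxo-2-phenylchroman-6-yl]methyl}propanedioate; 16 2-methylbut-3-yn-2-ol
Product: 17 di-tert-butyl 2-{[(2S)-5,7-bis(benzyloxy)-8-(3-hydroxy-3-methylbut-1-yn-1-yl)-4-oxo-2-phenylchroman-6-yl]methyl}propanedioate
Conditions: 16 (2 equiv), PdCl2(PPh3)2 (5 mol %), CuI (10 mol %), Et3N, THF, 45 °C
Reagents that add atoms: none
Why: Sonogashira coupling (zerovalent palladium formed in situ, copper acetylide as transmetalating partner), well suited to hindered 8-iodo flavonoids; triethylamine at moderate temperature is expected to be too weak a base to enolise C3 and open ring C.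

Step 10
Reactants: 17 di-tert-butyl 2-{[(2S)-5,7-bis(benzyloxy)-8-(3-hydroxy-3-methylbut-1-yn-1-yl)-4-oxo-2-phenylchroman-6-yl]methyl}propanedioate
Product: 18 di-tert-butyl 2-{[(2S)-5,7-bis(benzyloxy)-8-(3-methylbut-2-enoyl)-4-oxo-2-phenylchroman-6-yl]methyl}propanedioate
Conditions: Ph3PAuNTf2 (3 mol %), MeOH (1 equiv), toluene, rt
Reagents that add atoms: none
Why: Gold-catalysed Meyer–Schuster rearrangement: the cationic complex of monovalent gold activates the alkyne, oxygen is delivered to the aryl-bearing carbon while the tertiary hydroxyl leaves (a formal 1,3-hydroxyl shift through an allenol), and tautomerisation gives the aryl 2-methylprop-1-enyl ketone; the electron-rich arene and the tertiary carbinol both favour this regiochemistry over plain hydration.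

Step 11
Reactants: 18 di-tert-butyl 2-{[(2S)-5,7-bis(benzyloxy)-8-(3-methylbut-2-enoyl)-4-oxo-2-phenylchroman-6-yl]methyl}propanedioate
Product: 19 2-{[(2S)-5,7-bis(benzyloxy)-8-(3-methylbut-2-enoyl)-4-oxo-2-phenylchroman-6-yl]methyl}propanedioic acid
Conditions: TFA/CH2Cl2 (1:4), 0 °C → rt; toluene azeotrope below rt
Reagents that add atoms: none
Why: Acidolysis of the tert-butyl esters with loss of 2-methylpropene; the flavanone, the enone and the aryl benzyl ethers should tolerate short exposure to cold dilute acid, and the malonic acid is concentrated cold to avoid decarboxylation.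

Step 12
Reactants: 19 2-{[(2S)-5,7-bis(benzyloxy)-8-(3-methylbut-2-enoyl)-4-oxo-2-phenylchroman-6-yl]methyl}propanedioic acid
Product: 20 2-{[(2S)-5,7-bis(benzyloxy)-8-(3-methylbut-2-enoyl)-4-oxo-2-phenylchroman-6-yl]methyl}propanedioyl dichloride
Conditions: (COCl)2 (3 equiv), DMF (cat.), CH2Cl2, 0 °C → rt; evaporate, use crude
Reagents that add atoms: oxalyl chloride O=C(Cl)C(=O)Cl
Why: Acyl chloride formation by oxalyl chloride with catalytic DMF (chloroiminium activation); ketones, enone and ethers are inert, and the dichloride is taken on at once without purification.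

Step 13
Reactants: 21 pentan-3-one
Product: 22 (Z)-3-(trimethylsilyloxy)pent-2-ene
Conditions: TMSCl, NaI, Et3N, MeCN, rt
Reagents that add atoms: chlorotrimethylsilane C[Si](C)(C)Cl
Why: Silyl enol ether formation by soft enolisation with iodotrimethylsilane generated in situ and triethylamine, which should give mainly the thermodynamically preferred Z isomer; the ketone is symmetrical, so only one regioisomer exists.

Step 14
Reactants: 20 2-{[(2S)-5,7-bis(benzyloxy)-8-(3-methylbut-2-enoyl)-4-oxo-2-phenylchroman-6-yl]methyl}propanedioyl dichloride; 22 (Z)-3-(trimethylsilyloxy)pent-2-ene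
Product: 25 (2S)-5,7-bis(benzyloxy)-6-[(6-ethyl-4-hydroxy-5-methyl-2-oxo-2H-pyran-3-yl)methyl]-8-(3-methylbut-2-enoyl)-2-phenylchroman-4-one, via chlorocarbonyl ketene 23 (not isolated), via diketo acid chloride 24 (not isolated)
Conditions: 22 (2.5 equiv), CH2Cl2, −40 °C → rt; aq work-up
Reagents that add atoms: none
Why: The dichloride is expected to lose HCl to chlorocarbonyl ketene 23, whose ketene carbon is attacked by the nucleophilic carbon of 22 to form C4'–C5', and loss of Me3SiCl gives diketo acid chloride 24 (direct attack of 22 on an acyl chloride carbon would lead to the same adduct). The enol oxygen of the pentanone-derived ketone then acylates on the remaining acyl chloride to form O1'–C2', and tautomerisation gives the aromatic 4-hydroxy-2-pyranone. The closest known reaction is the formation of 4-hydroxy-2-pyranones from ketone silyl enol ethers and substituted malonyl dichlorides. The ring closes in a 6-exo-trig addition–elimination at the acyl chloride carbon. No stereocentre is created, since those of 24 vanish on enolisation, and C2 is untouched because neither base nor Lewis acid is present. The step needs acylation at carbon before oxygen, which is the inherent behaviour of a silyl enol ether toward a ketene, and the symmetry of pentan-3-one removes any regiochemical choice. Excess 22 takes up the HCl, both ring-A oxygens are benzylated so that neither phenol acylation nor closure onto the senecioyl ketone can occur, and low temperature should keep the flanking ether oxygens from attacking the acyl chloride.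

Step 15
Reactants: 25 (2S)-5,7-bis(benzyloxy)-6-[(6-ethyl-4-hydroxy-5-methyl-2-oxo-2H-pyran-3-yl)methyl]-8-(3-methylbut-2-enoyl)-2-phenylchroman-4-one
Product: 26 (2S)-6-[(6-ethyl-4-hydroxy-5-methyl-2-oxo-2H-pyran-3-yl)methyl]-5,7-dihydroxy-8-(3-methylbut-2-enoyl)-2-phenylchroman-4-one
Conditions: BCl3 (6 equiv), C6HMe5 (8 equiv), CH2Cl2, −78 °C; MeOH quench at −78 °C
Reagents that add atoms: none
Why: Lewis-acid debenzylation: BCl3 coordinates the ether oxygens, each of which is ortho to a carbonyl group so that chelation speeds the cleavage, and pentamethylbenzene captures the benzyl cation by Friedel–Crafts alkylation so that it cannot benzylate ring A or the pyranone; at −78 °C with a cold quench the enone, the pyranone and C2 should be untouched and the freed 7-hydroxyl has no time to add to the senecioyl enone.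

## Compound list

1 | 3,5-bis(benzyloxy)phenol | Oc1cc(OCc2ccccc2)cc(OCc2ccccc2)c1 | starting material
2 | [2,6-bis(benzyloxy)-4-hydroxybenzylidene]dimethyliminium dichlorophosphate | C[N+](C)=Cc1c(OCc2ccccc2)cc(O)cc1OCc1ccccc1.[O-]P(=O)(Cl)Cl | intermediate (not isolated)
3 | 2,6-bis(benzyloxy)-4-hydroxybenzaldehyde | O=Cc1c(OCc2ccccc2)cc(O)cc1OCc1ccccc1 | intermediate
4 | di-tert-butyl propanedioate | CC(C)(C)OC(=O)CC(=O)OC(C)(C)C | starting material
5 | di-tert-butyl 2-[2,6-bis(benzyloxy)-4-hydroxybenzylidene]propanedioate | CC(C)(C)OC(=O)C(=Cc1c(OCc2ccccc2)cc(O)cc1OCc1ccccc1)C(=O)OC(C)(C)C | intermediate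
6 | di-tert-butyl 2-[2,6-bis(benzyloxy)-4-hydroxybenzyl]propanedioate | CC(C)(C)OC(=O)C(Cc1c(OCc2ccccc2)cc(O)cc1OCc1ccccc1)C(=O)OC(C)(C)C | intermediate
7 | di-tert-butyl 2-[2,6-bis(benzyloxy)-4-hydroxy-3-iodobenzyl]propanedioate | CC(C)(C)OC(=O)C(Cc1c(OCc2ccccc2)cc(O)c(I)c1OCc1ccccc1)C(=O)OC(C)(C)C | intermediate
8 | tributyl(1-ethoxyethenyl)stannane | CCCC[Sn](CCCC)(CCCC)C(=C)OCC | starting material
9 | di-tert-butyl 2-[2,6-bis(benzyloxy)-3-(1-ethoxyethenyl)-4-hydroxybenzyl]propanedioate | CCOC(=C)c1c(O)cc(OCc2ccccc2)c(CC(C(=O)OC(C)(C)C)C(=O)OC(C)(C)C)c1OCc1ccccc1 | intermediate (not isolated)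
10 | di-tert-butyl 2-[3-acetyl-2,6-bis(benzyloxy)-4-hydroxybenzyl]propanedioate | CC(=O)c1c(O)cc(OCc2ccccc2)c(CC(C(=O)OC(C)(C)C)C(=O)OC(C)(C)C)c1OCc1ccccc1 | intermediate
11 | di-tert-butyl 2-{2,6-bis(benzyloxy)-3-[(2E)-3-(dimethylamino)prop-2-enoyl]-4-hydroxybenzyl}propanedioate | CN(C)/C=C/C(=O)c1c(O)cc(OCc2ccccc2)c(CC(C(=O)OC(C)(C)C)C(=O)OC(C)(C)C)c1OCc1ccccc1 | intermediate (not isolated)
12 | di-tert-butyl 2-{[5,7-bis(benzyloxy)-4-oxo-4H-chromen-6-yl]methyl}propanedioate | O=c1ccoc2cc(OCc3ccccc3)c(CC(C(=O)OC(C)(C)C)C(=O)OC(C)(C)C)c(OCc3ccccc3)c12 | intermediate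
13 | phenylboronic acid | OB(O)c1ccccc1 | starting material
14 | di-tert-butyl 2-{[(2S)-5,7-bis(benzyloxy)-4-oxo-2-phenylchroman-6-yl]methyl}propanedioate | CC(C)(C)OC(=O)C(Cc1c(OCc2ccccc2)cc2c(c1OCc1ccccc1)C(=O)C[C@@H](c1ccccc1)O2)C(=O)OC(C)(C)C | intermediate
15 | di-tert-butyl 2-{[(2S)-5,7-bis(benzyloxy)-8-iodo-4-oxo-2-phenylchroman-6-yl]methyl}propanedioate | CC(C)(C)OC(=O)C(Cc1c(OCc2ccccc2)c(I)c2c(c1OCc1ccccc1)C(=O)C[C@@H](c1ccccc1)O2)C(=O)OC(C)(C)C | intermediate
16 | 2-methylbut-3-yn-2-ol | CC(C)(O)C#C | starting material
17 | di-tert-butyl 2-{[(2S)-5,7-bis(benzyloxy)-8-(3-hydroxy-3-methylbut-1-yn-1-yl)-4-oxo-2-phenylchroman-6-yl]methyl}propanedioate | CC(C)(C)OC(=O)C(Cc1c(OCc2ccccc2)c(C#CC(C)(C)O)c2c(c1OCc1ccccc1)C(=O)C[C@@H](c1ccccc1)O2)C(=O)OC(C)(C)C | intermediate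
18 | di-tert-butyl 2-{[(2S)-5,7-bis(benzyloxy)-8-(3-methylbut-2-enoyl)-4-oxo-2-phenylchroman-6-yl]methyl}propanedioate | CC(C)(C)OC(=O)C(Cc1c(OCc2ccccc2)c(C(=O)C=C(C)C)c2c(c1OCc1ccccc1)C(=O)C[C@@H](c1ccccc1)O2)C(=O)OC(C)(C)C | intermediate
19 | 2-{[(2S)-5,7-bis(benzyloxy)-8-(3-methylbut-2-enoyl)-4-oxo-2-phenylchroman-6-yl]methyl}propanedioic acid | OC(=O)C(Cc1c(OCc2ccccc2)c(C(=O)C=C(C)C)c2c(c1OCc1ccccc1)C(=O)C[C@@H](c1ccccc1)O2)C(=O)O | intermediate
20 | 2-{[(2S)-5,7-bis(benzyloxy)-8-(3-methylbut-2-enoyl)-4-oxo-2-phenylchroman-6-yl]methyl}propanedioyl dichloride | O=C1C[C@@H](c2ccccc2)Oc2c(C(=O)C=C(C)C)c(OCc3ccccc3)c(CC(C(=O)Cl)C(=O)Cl)c(OCc3ccccc3)c21 | intermediate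
21 | pentan-3-one | CCC(=O)CC | starting material
22 | (Z)-3-(trimethylsilyloxy)pent-2-ene | C/C=C(\O[Si](C)(C)C)CC | intermediate
23 | 2-{[(2S)-5,7-bis(benzyloxy)-8-(3-methylbut-2-enoyl)-4-oxo-2-phenylchroman-6-yl]methyl}-3-oxoprop-2-enoyl chloride | O=C1C[C@@H](c2ccccc2)Oc2c(C(=O)C=C(C)C)c(OCc3ccccc3)c(CC(=C=O)C(=O)Cl)c(OCc3ccccc3)c21 | intermediate (not isolated)
24 | 2-{[(2S)-5,7-bis(benzyloxy)-8-(3-methylbut-2-enoyl)-4-oxo-2-phenylchroman-6-yl]methyl}-4-methyl-3,5-dioxoheptanoyl chloride (mixture of diastereomers) | O=C1C[C@@H](c2ccccc2)Oc2c(C(=O)C=C(C)C)c(OCc3ccccc3)c(CC(C(=O)Cl)C(=O)C(C)C(=O)CC)c(OCc3ccccc3)c21 | intermediate (not isolated)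
25 | (2S)-5,7-bis(benzyloxy)-6-[(6-ethyl-4-hydroxy-5-methyl-2-oxo-2H-pyran-3-yl)methyl]-8-(3-methylbut-2-enoyl)-2-phenylchroman-4-one | O=C1C[C@@H](c2ccccc2)Oc2c(C(=O)C=C(C)C)c(OCc3ccccc3)c(Cc3c(O)c(C)c(CC)oc3=O)c(OCc3ccccc3)c21 | intermediate
26 | (2S)-6-[(6-ethyl-4-hydroxy-5-methyl-2-oxo-2H-pyran-3-yl)methyl]-5,7-dihydroxy-8-(3-methylbut-2-enoyl)-2-phenylchroman-4-one | CCc1oc(=O)c(Cc2c(O)c(C(=O)C=C(C)C)c3c(c2O)C(=O)C[C@@H](c2ccccc2)O3)c(O)c1C | target

## Step count and least certain steps

Total step count: 15. Longest linear sequence: 14 steps (steps 1–12, 14 and 15, from 1); step 13 is a one-step side branch.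

**Step 14 (key step).** The hindered dichloride may acylate carbon slowly, so that O-acylation of 22, self-condensation of the ketene, hydrochlorination of the enone, or attack of a flanking benzyl ether oxygen on the acyl chloride (lactone formation with loss of benzyl chloride) overtakes the annulation. Fallback: run the annulation on a substrate that has no enone and install the senecioyl group afterwards. It sets out from 15. Acidolysis as in step 11 gives the 8-iodo malonic acid F1, oxalyl chloride gives the 8-iodo malonyl dichloride F2, and reaction with 22 as in step 14 gives the 8-iodo pyranone F3. Sonogashira coupling with 16 gives the alkynol pyranone F4, and gold-catalysed Meyer–Schuster rearrangement of F4 comes back to the route at 25.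

**Step 7.** Face selectivity may be insufficient, ring C of the product may open to the chalcone under the hydroxo-rhodium conditions, or protodeboronation may outrun addition to the hindered, electron-rich chromone. Fallback: close ring C by oxa-Michael addition instead of arylation. It sets out from 10. Claisen–Schmidt condensation with benzaldehyde (KOH, EtOH) gives the 2-hydroxychalcone F5. Enantioselective intramolecular oxa-Michael addition under a bifunctional cinchona-alkaloid thiourea (the pseudo-enantiomer that leads to 2S, with enrichment by crystallisation if needed) comes back at 14, bypassing 11 and 12.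

**Step 10.** Other reactions of the gold-activated alkyne may compete: attack of the 7-benzyloxy oxygen with benzyl migration to a benzofuran, or hydration with the opposite regiochemistry. In step 9 just before it, the amine may open ring C. Fallback: carbonylative Stille coupling of 15 with tributyl(2-methylprop-1-en-1-yl)stannane under CO (PdCl2(PPh3)2, toluene, 80 °C) forms the aryl ketone in one neutral operation. It sets out from 15 and comes back at 18, and it makes no new compound (F0).

**Step 15.** After loss of the 7-O-benzyl group the phenol may add to the senecioyl enone under the Lewis acid (closure to a 2,2-dimethylchromanone), or the Lewis acid may open ring C with loss of configuration at C2. Fallback: remove the benzyl ethers before the enone exists and bring the senecioyl group in last. It sets out from 15 and passes through F1, F2 and F3 as described for step 14. BCl3 with pentamethylbenzene then converts F3 into the 8-iodo-5,7-dihydroxy pyranone flavanone F6. Carbonylative Stille coupling of F6 with tributyl(2-methylprop-1-en-1-yl)stannane under CO comes back at 26.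

**Step 2.** The condensation may stall, because the para-phenoxide formed under amine catalysis turns the doubly ortho-substituted aldehyde into a poorly electrophilic vinylogous carboxylate. Fallback: use a quinone methide instead of a carbonyl condensation. It sets out from 3. NaBH4 reduction gives the benzylic alcohol 3,5-bis(benzyloxy)-4-(hydroxymethyl)phenol F7, which under mild base loses water to the para-quinone methide F8. 1,6-Addition of the sodium salt of 4 comes back at 6, bypassing 5.

**Step 5.** Oxidative addition and transmetalation may be slow at the doubly ortho-substituted, electron-rich iodophenol, so that protodeiodination back to 6 dominates; over-iodination in step 4 would also feed this step poorly. Fallback: a photo-Fries rearrangement in place of cross-coupling. It sets out from 6. O-Acetylation (Ac2O, pyridine) gives the aryl acetate F9. Irradiation at 254 nm moves the acetyl group to the ortho carbon, the para position being blocked, and comes back at 10, bypassing 7 and 9.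

## Further compounds

F1 | step 14 | 2-{[(2S)-5,7-bis(benzyloxy)-8-iodo-4-oxo-2-phenylchroman-6-yl]methyl}propanedioic acid | OC(=O)C(Cc1c(OCc2ccccc2)c(I)c2c(c1OCc1ccccc1)C(=O)C[C@@H](c1ccccc1)O2)C(=O)O
F2 | step 14 | 2-{[(2S)-5,7-bis(benzyloxy)-8-iodo-4-oxo-2-phenylchroman-6-yl]methyl}propanedioyl dichloride | ClC(=O)C(Cc1c(OCc2ccccc2)c(I)c2c(c1OCc1ccccc1)C(=O)C[C@@H](c1ccccc1)O2)C(=O)Cl
F3 | step 14 | (2S)-5,7-bis(benzyloxy)-6-[(6-ethyl-4-hydroxy-5-methyl-2-oxo-2H-pyran-3-yl)methyl]-8-iodo-2-phenylchroman-4-one | CCc1oc(=O)c(Cc2c(OCc3ccccc3)c(I)c3c(c2OCc2ccccc2)C(=O)C[C@@H](c2ccccc2)O3)c(O)c1C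
F4 | step 14 | (2S)-5,7-bis(benzyloxy)-6-[(6-ethyl-4-hydroxy-5-methyl-2-oxo-2H-pyran-3-yl)methyl]-8-(3-hydroxy-3-methylbut-1-yn-1-yl)-2-phenylchroman-4-one | CCc1oc(=O)c(Cc2c(OCc3ccccc3)c(C#CC(C)(C)O)c3c(c2OCc2ccccc2)C(=O)C[C@@H](c2ccccc2)O3)c(O)c1C
F5 | step 7 | di-tert-butyl 2-{2,6-bis(benzyloxy)-4-hydroxy-3-[(2E)-3-phenylprop-2-enoyl]benzyl}propanedioate | O=C(/C=C/c1ccccc1)c1c(O)cc(OCc2ccccc2)c(CC(C(=O)OC(C)(C)C)C(=O)OC(C)(C)C)c1OCc1ccccc1
F0 | step 10 | none | none
F6 | step 15 | (2S)-6-[(6-ethyl-4-hydroxy-5-methyl-2-oxo-2H-pyran-3-yl)methyl]-5,7-dihydroxy-8-iodo-2-phenylchroman-4-one | CCc1oc(=O)c(Cc2c(O)c(I)c3c(c2O)C(=O)C[C@@H](c2ccccc2)O3)c(O)c1C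
F7 | step 2 | 3,5-bis(benzyloxy)-4-(hydroxymethyl)phenol | OCc1c(OCc2ccccc2)cc(O)cc1OCc1ccccc1
F8 | step 2 | 3,5-bis(benzyloxy)-4-methylidenecyclohexa-2,5-dien-1-one | C=C1C(OCc2ccccc2)=CC(=O)C=C1OCc1ccccc1
F9 | step 5 | di-tert-butyl 2-[4-(acetyloxy)-2,6-bis(benzyloxy)benzyl]propanedioate | CC(=O)Oc1cc(OCc2ccccc2)c(CC(C(=O)OC(C)(C)C)C(=O)OC(C)(C)C)c(OCc2ccccc2)c1
A1 | alternative 1 | 2,4-dimethoxy-6-[(1-phenylethenyl)oxy]benzaldehyde | O=Cc1c(OC)cc(OC)cc1OC(=C)c1ccccc1
A2 | alternative 1 | (2S)-5,7-dimethoxyflavanone | O=C1C[C@@H](c2ccccc2)Oc2cc(OC)cc(OC)c21
A3 | alternative 2 | methyl 3-oxo-4-[(2S)-4-oxo-2-phenyl-3,4-dihydro-2H-pyran-6-yl]butanoate | COC(=O)CC(=O)CC1=CC(=O)C[C@@H](c2ccccc2)O1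
A4 | alternative 2 | (2S)-5,7-dihydroxyflavanone | O=C1C[C@@H](c2ccccc2)Oc2cc(O)cc(O)c21
A5 | alternative 3 | 3,5-bis(benzyloxy)-2-(trimethylsilyl)phenyl trifluoromethanesulfonate | FC(F)(F)S(=O)(=O)Oc1cc(OCc2ccccc2)cc(OCc2ccccc2)c1[Si](C)(C)C
A6 | alternative 3 | methyl (3S)-3-hydroxy-3-phenylpropanoate | COC(=O)C[C@@H](c1ccccc1)O
A7 | alternative 3 | (2S)-5,7-bis(benzyloxy)flavanone | O=C1C[C@@H](c2ccccc2)Oc2cc(OCc3ccccc3)cc(OCc3ccccc3)c21
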